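The numbers in the tables were computed with constants of no real substance; the scatter is artificial.

In a one-step world the catalyst turns substrate over at a steady pace, and conversion is a clock set by catalyst per substrate. The first of two chemists holds this view of the flask below.

| setting | oak | elm | maple | flask |
|---|---|---|---|---|
| substrate | 0.050 M | 0.20 M | 0.10 M | 0.10 M |
| gas phase | 17 mM (held) | 17 mM (held) | 17 mM (held) | 17 mM (held) |
| catalyst | 0.50 mM | 0.50 mM | 1 mM | 0.50 mM |
| remark | run made earlier | run made earlier | run made earlier |  |
| time |  |  |  | 25 min |

- oak (time / min: product / %, substrate / %): 4.00: 9.4, 89.7; 8.00: 20.8, 78.3; 12.0: 30.0, 68.9; 15.0: 35.5, 63.6; 20.0: 42.6, 56.8; 25.0: 46.4, 52.4; 30.0: 49.1, 50.6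
- elm (time / min: product / %, substrate / %): 2.50: 1.8, 98.2; 4.00: 2.2, 97.1; 6.00: 5.2, 94.3; 8.00: 6.8, 93.0; 12.0: 10.2, 88.9; 20.0: 18.0, 82.0; 30.0: 25.1, 74.2
- maple (time / min: product / %, substrate / %): 2.50: 4.8, 94.4; 5.00: 11.8, 87.1; 8.00: 20.7, 79.2; 15.0: 35.0, 64.4; 30.0: 49.1, 50.4

(each reading ± 0.3 percentage points)

- at the start none of the gas phase is in solution

- violet: doubling the amount of catalyst, all else as stated
- ochre: doubling the transfer coefficient of the gas phase, all else as stated
- red: doubling the saturation concentration of gas phase, all else as stated

1. the product standing at 25 min, as a percentage of the substrate charged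
2. the change that raises the amount of product at 25 min, in percent of the substrate charged most ("none" if none brings more than 2 percentage points) (violet / ochre / red / none)
3. amount of product at 25 min, in percent of the substrate charged, after ochre

The first chemist points to oak and maple: equal catalyst-to-substrate ratios, and 49.1% and 49.1% at 30.0 min. The flask has half of oak's ratio, so its 25 min count as 12.5 min on oak's clock. Elm's 30.0 min count as 7.50 min, yet its 25.1% exceeds oak's 20.8% at 8.00 min and matches oak at 9.87 min. The flask's substrate is the geometric mean of oak's and elm's, so I take the square root of that stretch, which gives 14.3 min on oak's clock and 34.3% product. For him violet simply runs the clock faster.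

The second chemist accepts that figure and rejects the world. Oak's last gains, 3.8 percentage points and then 2.7 points, shrink while 50.6% of substrate stands, which she reads as a reversible step nearing its equilibrium position. She treats what remains as a correction to the last reading, summing the gains as a geometric series, and reads a ceiling of 55.7%, with large scatter. That makes the stall ratio, product over substrate where a flask stops, 1.26. The readings do not test the gas, so she assumes it enters the product and the stall ratio follows its saturation concentration. Red then gives 2.52 and a ceiling of 71.6%, above 55.7%, while violet and ochre leave the ceiling alone. I side with her: red.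

The forecast, on the first chemist's side, gives 34.5%, names violet and puts ochre at 36%: “Red is untested because gas order is unknown”.

The simulation gives 35.3% and 38.2% after ochre. Red gains 26 points, violet 11 points and ochre 3 points, so the best change is red.

    substrate + dissolved gas + catalyst ⇌ catalyst + product (K = 66.0 M⁻¹, k = 25000 M⁻² min⁻¹)
    gas phase ⇌ dissolved gas, rate k2*(csat - [dissolved gas]) (kL = 0.614 min⁻¹)
    substrate + catalyst ⇌ idle complex, settled at all times (K = 74.9 M⁻¹)

At 25.0 min the flask's product over substrate is 0.549, a share of 0.436 of the stall ratio read from oak. The neighbouring flask, with 0.025 M of substrate, reaches 50.0 min on oak's clock, past oak's last reading, so it is held against the stall ratio. That neighbouring flask gives 51.1% of product beside 47.9% of substrate, a ratio of 1.07, which is below the 1.26 read from oak with its large scatter and is 0.951 of the 1.12 at which the asked flask stands after 250 min.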